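**Reading time.** We read at 6.0 d, later than the last noon reading at 30.0 h. So the first question about a flask is whether it still moves at that time or has stopped.

| flask | substrate | coupling partner | temperature | remark | time |
|---|---|---|---|---|---|
| noon | 0.078 M | 0.0781 M | 90 °C | run made earlier |  |
| Tuesday's | 0.071 M | 0.120 M | 90 °C |  | 6.0 d |
| Wednesday's | 0.10 M | 0.120 M | 120 °C |  | 6.0 d |
| Thursday's | 0.040 M | 0.150 M | 110 °C |  | 6.0 d |
| Saturday's | 0.020 M | 0.120 M | 110 °C |  | 6.0 d |
| Monday's | 0.071 M | 0.0781 M | 90 °C |  | 6.0 d |
| Sunday's | 0.20 M | 0.0781 M | 90 °C |  | 6.0 d |

noon run (percent of the substrate charged)

| time / h | target / % | substrate / % |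
|---|---|---|
| 4.00 | 14 | 87 |
| 10.0 | 28 | 76 |
| 20.0 | 37 | 59 |
| 30.0 | 45 | 52 |

(standard deviation of a reading: 1.5 percentage points)

- what is said of target includes crystals
- crystals is a solid; its amount is given per volume of the solution
- the numbers in the tables scatter with a standard deviation of 1.5 percentage points
- what may be going on: substrate + coupling partner -> target; 2 coupling partner -> side product; crystals <-> target
- the earlier runs do not show what temperature does; that part of a forecast is a guess

- all flasks from highest to lowest amount of target, in percent of the substrate charged, at 6.0 d (Tuesday's / Wednesday's / Thursday's / Saturday's / Monday's / Sunday's)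
- the amount of target, in percent of the substrate charged of the flask you put first, at 6.0 d
- the amount of target, in percent of the substrate charged of the flask you put last, at 6.0 d

**Bench rule.** One turn of coupling takes one coupling partner for one substrate. So target, crystals counted, cannot pass the charge of partner over the charge of substrate, taken as a fraction of the substrate charged. For Sunday's this partner ceiling, charged partner over charged substrate, is 39.0%. Partner is the limiting reagent there, and whatever goes to side product lowers the yield below that line.

**Its border.** The rule stops working where the ratio reaches one. The noon run sits there at 1.00, and its target already read 45% at 30.0 h, above Sunday's ceiling. Monday's has 1.10 and Wednesday's 1.20. Above one the rule says nothing, and rates and the guessed temperature take over. Sunday's has the lowest ratio, so we put it last.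

**Mean curve.** Does Sunday's reach its line in time? Substrate stands in excess, so partner falls in a pseudo-first-order way, at a rate that follows the substrate left. If Sunday's reaches its ceiling, that substrate goes from the full charge down to 61.0%, and we replace the curve by its mean, 80.5%. With the second-order constant read from the first noon reading, the partner's life, its time to fall by a factor e, comes to 13.0 h. Now we check the error. Using the end value of the substrate instead stretches the life to 17.1 h, and the reading still comes after 8.42 such lives. So we expect Sunday's to have stopped by the reading, somewhat below 39.0%. The noon readings show no partner, so we leave the share lost to side product open.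

The forecast gave Thursday's > Saturday's > Tuesday's > Wednesday's > Monday's > Sunday's, with 98% first and 34% last, and called Sunday's “partner-limited”.

**What stands.** The flasks give Saturday's > Thursday's > Tuesday's > Monday's > Wednesday's > Sunday's, with 91.1% in Saturday's and 33.3% in Sunday's.

    substrate + coupling partner → target (k = 0.520 L mol⁻¹ h⁻¹, Ea = 77.0 kJ mol⁻¹)
    2 coupling partner → side product (k = 0.211 L mol⁻¹ h⁻¹, Ea = 106 kJ mol⁻¹)
    crystals ⇌ target, rate k3*(cs3 - [target]) while solid is left; crystals form when [target] > cs3 (solubility = 4.10 mM, k = 8.71 h⁻¹)
    (constants at 90 °C)

Sunday's holds 33.3% of target with 0% of its partner left, which fills 85.4% of the ceiling. Left ten times as long it still reads 33.3%. The neighbouring flask has the partner charge of Sunday's but 0.34 M of substrate, so its ceiling is 23.0%. There 0% of the partner is left, and target stands at 20.9%, which fills 90.9% of that ceiling.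

All runs are simulated for an exercise; the scatter is artificial.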